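**Plan**
- Retrosynthetic cuts, in order: the C2–Br and C3–Br bonds, then the C2=C3 bond of the pyrrole ring (Wittig), then N1–C2 (formyl), C3–P, the benzylic C–Br bond and C7a–N (nitration).
- Enabling feature: C3 is benzylic to C3a, and C2 hangs on N1 at the neighbouring C7a. An ylide carbon and a formamide carbon therefore sit ortho to each other on the benzene ring that already carries Br at C5 and C6.
- Forward order: the dibromobenzene ring is bought. Nitration, benzylic bromination, phosphonium salt formation, nitro reduction and N-formylation load it. The pyrrole ring, the only ring made, closes in step 6.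
- The two pyrrole bromines go on last by electrophilic substitution, C3 before C2.
- Stereochemistry: the target is flat and achiral, so nothing has to be set. The two sp3 carbons of the transient oxaphosphetane vanish with Ph3P=O.

Key step: step 6

Assumption: all phosphonium salts are carried as bromides, and the transient oxaphosphetane of the key step is drawn as one enantiomer of a racemate.

**Step 1**
Reactants: 1 3,4-dibromotoluene
Product: 2 4,5-dibromo-2-nitrotoluene
Conditions: HNO3 (70%), conc. H2SO4, 0 °C to rt; recrystallisation from EtOH
Reagents that add atoms: nitric acid, O[N+](=O)[O-]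
Why: In this electrophilic aromatic nitration the nitronium ion should enter at C6, the only open position that is both ortho to the methyl group and para to a bromine without being wedged between two substituents, and minor isomers should be removed by crystallisation.

**Step 2**
Reactants: 2 4,5-dibromo-2-nitrotoluene
Product: 3 4,5-dibromo-2-nitrobenzyl bromide
Conditions: NBS (1.05 equiv), AIBN (5 mol%), PhCF3, reflux, visible-light lamp
Reagents that add atoms: N-bromosuccinimide, O=C1CCC(=O)N1Br
Why: In this Wohl–Ziegler radical bromination the only sp3 C–H bonds of 2 are benzylic, and holding NBS near one equivalent should keep the gem-dibromide low.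

**Step 3**
Reactants: 3 4,5-dibromo-2-nitrobenzyl bromide; 4 triphenylphosphine
Product: 5 (4,5-dibromo-2-nitrobenzyl)triphenylphosphonium bromide
Conditions: toluene, 90 °C; the salt is filtered off and washed with toluene
Reagents that add atoms: none
Why: This is an SN2 quaternisation of a phosphine by a primary benzylic bromide, in which the aryl bromides are inert without a metal catalyst and precipitation of the salt should leave unreacted 2 in the mother liquor.

**Step 4**
Reactants: 5 (4,5-dibromo-2-nitrobenzyl)triphenylphosphonium bromide
Product: 6 (2-amino-4,5-dibromobenzyl)triphenylphosphonium bromide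
Conditions: Fe powder (5 equiv), 48% aq HBr (6.5 equiv), EtOH, 70 °C; filtration through Celite, extraction into CH2Cl2
Reagents that add atoms: none
Why: In this Béchamp-type reduction, iron metal in dilute acid should take NO2 to NH2 without hydrogenolysis of the aryl C–Br or benzylic C–P bonds, and HBr as the acid keeps bromide as the only counter-ion.

**Step 5**
Reactants: 6 (2-amino-4,5-dibromobenzyl)triphenylphosphonium bromide
Product: 7 (4,5-dibromo-2-formamidobenzyl)triphenylphosphonium bromide
Conditions: HCO2H/Ac2O (premixed, 55 °C, 2 h), then 6, CH2Cl2, 0 °C to rt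
Reagents that add atoms: formic acid, OC=O, delivered as acetic formic anhydride, CC(=O)OC=O
Why: In this N-formylation with a mixed anhydride the weakly nucleophilic aniline attacks the less hindered, more electrophilic formyl carbonyl, and the base-free acidic medium leaves the phosphonium CH2 untouched.

**Step 6**
Reactants: 7 (4,5-dibromo-2-formamidobenzyl)triphenylphosphonium bromide
Product: 10 5,6-dibromo-1H-indole, via benzylic ylide 8 (not isolated), via cis-fused oxaphosphetane 9 (not isolated)
Conditions: DBU (2.0 equiv), anhydrous toluene, reflux, N2
Reagents that add atoms: none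
Why: DBU takes a proton from the P+–CH2 group of 7, the most acidic site because the phosphonium centre and the dibromoarene both stabilise the carbanion, and gives the semistabilised ylide 8 in a low concentration that is refilled as it is consumed. The ylide carbon (later C3) adds to the formamide carbon (later C2) held ortho to it, a 5-exo-trig closure of the pyrrole ring, and the adduct collapses through the cis-fused oxaphosphetane 9, whose cycloreversion expels triphenylphosphine oxide and leaves C2=C3. The closest known reaction type is the intramolecular Wittig indole synthesis from (2-acylaminobenzyl)triphenylphosphonium salts, here run on the formyl member, whose carbonyl is the least hindered and most electrophilic of the amide series. No stereocentre remains, since both sp3 carbons of 9 become sp2 on loss of the phosphine oxide. The step needs chemoselectivity: ylide formation and carbonyl attack must win over N–H deprotonation, ylide hydrolysis and any reaction at the C5 and C6 bromines, which is secured by the acidity gap between P+–CH2 and N–H, the closeness of the two partners, a dry medium and a neutral amidine base that cannot trigger halogen–metal exchange, halogen migration or aryne formation. The strong P=O bond and the gain of indole aromaticity make the closure irreversible.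

**Step 7**
Reactants: 10 5,6-dibromo-1H-indole
Product: 12 2,3,5,6-tetrabromo-1H-indole, via 3,5,6-tribromo-1H-indole 11 (not isolated)
Conditions: NBS (2.1 equiv), silica gel, CH2Cl2, 0 °C to rt, dark
Reagents that add atoms: N-bromosuccinimide, O=C1CCC(=O)N1Br
Why: In this electrophilic aromatic substitution of the enamine-like pyrrole ring the first equivalent of NBS brominates C3, the most nucleophilic carbon, and the second takes C2 (directly or through a 3,3-dibromoindolenine that shifts one bromine), while the benzene ring, deactivated by two bromines and open only at the crowded C4 and C7, should stay untouched.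

**Compound list**
1 | 3,4-dibromotoluene | Cc1ccc(Br)c(Br)c1 | starting material
2 | 4,5-dibromo-2-nitrotoluene (1,2-dibromo-4-methyl-5-nitrobenzene) | Cc1cc(Br)c(Br)cc1[N+](=O)[O-] | intermediate
3 | 4,5-dibromo-2-nitrobenzyl bromide | BrCc1cc(Br)c(Br)cc1[N+](=O)[O-] | intermediate
4 | triphenylphosphine | c1ccc(cc1)P(c1ccccc1)c1ccccc1 | starting material
5 | (4,5-dibromo-2-nitrobenzyl)triphenylphosphonium bromide | [O-][N+](=O)c1cc(Br)c(Br)cc1C[P+](c1ccccc1)(c1ccccc1)c1ccccc1.[Br-] | intermediate
6 | (2-amino-4,5-dibromobenzyl)triphenylphosphonium bromide | Nc1cc(Br)c(Br)cc1C[P+](c1ccccc1)(c1ccccc1)c1ccccc1.[Br-] | intermediate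
7 | (4,5-dibromo-2-formamidobenzyl)triphenylphosphonium bromide | O=CNc1cc(Br)c(Br)cc1C[P+](c1ccccc1)(c1ccccc1)c1ccccc1.[Br-] | intermediate
8 | benzylic ylide, (4,5-dibromo-2-formamidobenzylidene)triphenylphosphorane | O=CNc1cc(Br)c(Br)cc1C=P(c1ccccc1)(c1ccccc1)c1ccccc1 | intermediate
9 | cis-fused oxaphosphetane: 5,6-dibromoindoline bridged by O on C2 and PPh3 on C3 (racemic, one enantiomer drawn) | Brc1cc2N[C@@H]3OP(c4ccccc4)(c4ccccc4)(c4ccccc4)[C@@H]3c2cc1Br | intermediate
10 | 5,6-dibromo-1H-indole | Brc1cc2cc[nH]c2cc1Br | intermediate
11 | 3,5,6-tribromo-1H-indole | Brc1c[nH]c2cc(Br)c(Br)cc12 | intermediate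
12 | 2,3,5,6-tetrabromo-1H-indole | Brc1cc2[nH]c(Br)c(Br)c2cc1Br | target

Total step count: 7. Longest linear sequence: 7 steps (1 to 12).

**Steps most likely to fail**

**Step 6.**
- Risk: deprotonation of the formamide N–H may dull the carbonyl before the ylide attacks. Traces of water may also hydrolyse the ylide and cleave the C–P bond.
- Fallback: it sets out from 6 and keeps the C2–C3 Wittig closure, but changes the carbonyl partner and the oxidation level at C2.
- Amine 6 is acylated with ethyl chlorooxoacetate and pyridine in CH2Cl2 at 0 °C to give {4,5-dibromo-2-[(ethoxyoxalyl)amino]benzyl}triphenylphosphonium bromide F1. Its amide carbonyl is activated by the neighbouring ester.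
- DBU in refluxing toluene should then close ethyl 5,6-dibromo-1H-indole-2-carboxylate F2.
- LiOH in THF/H2O followed by acidification gives 5,6-dibromo-1H-indole-2-carboxylic acid F3.
- Silver-catalysed protodecarboxylation (Ag2CO3, AcOH, DMSO, 120 °C) returns to the route at 10.

**Step 7.**
- Risk: the sequence may stall after the first bromination. The N–H indole may be oxidised at C2 by adventitious water, or bromine may migrate under acid catalysis.
- Fallback: it sets out from 10 and installs the C2 bromine by C–H borylation and ipso-substitution, not by electrophilic attack.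
- [Ir(OMe)(cod)]2, 4,4'-di-tert-butyl-2,2'-bipyridine and B2pin2 in THF at 60 °C should borylate the sterically free, most acidic C2–H. The product is 5,6-dibromo-2-(4,4,5,5-tetramethyl-1,3,2-dioxaborolan-2-yl)-1H-indole F4.
- CuBr2 in MeOH/H2O at 80 °C converts it into 2,5,6-tribromo-1H-indole F5.
- One equivalent of NBS in DMF at 0 °C performs the easy C3 bromination and rejoins the route at 12.

**Step 2.**
- Risk: hydrogen abstraction from a methyl group next to a nitro group on an electron-poor ring is slow. Incomplete conversion and over-bromination may then run side by side.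
- Fallback: it sets out from 2 and uses the C–H acidity of the o-nitrotoluene in place of radical chemistry.
- N,N-dimethylformamide dimethyl acetal in DMF at 120 °C gives (E)-2-(4,5-dibromo-2-nitrophenyl)-N,N-dimethylethenamine F6.
- NaIO4 in THF/H2O cleaves the enamine double bond to 4,5-dibromo-2-nitrobenzaldehyde F7.
- NaBH4 in MeOH at 0 °C gives (4,5-dibromo-2-nitrophenyl)methanol F8.
- PBr3 in CH2Cl2 at 0 °C returns to the route at 3.

**Further compounds**
F1 | step 6 | {4,5-dibromo-2-[(ethoxyoxalyl)amino]benzyl}triphenylphosphonium bromide | CCOC(=O)C(=O)Nc1cc(Br)c(Br)cc1C[P+](c1ccccc1)(c1ccccc1)c1ccccc1.[Br-]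
F2 | step 6 | ethyl 5,6-dibromo-1H-indole-2-carboxylate | CCOC(=O)c1cc2cc(Br)c(Br)cc2[nH]1
F3 | step 6 | 5,6-dibromo-1H-indole-2-carboxylic acid | OC(=O)c1cc2cc(Br)c(Br)cc2[nH]1
F4 | step 7 | 5,6-dibromo-2-(4,4,5,5-tetramethyl-1,3,2-dioxaborolan-2-yl)-1H-indole | CC1(C)OB(OC1(C)C)c1cc2cc(Br)c(Br)cc2[nH]1
F5 | step 7 | 2,5,6-tribromo-1H-indole | Brc1cc2cc(Br)c(Br)cc2[nH]1
F6 | step 2 | (E)-2-(4,5-dibromo-2-nitrophenyl)-N,N-dimethylethenamine | CN(C)/C=C/c1cc(Br)c(Br)cc1[N+](=O)[O-]
F7 | step 2 | 4,5-dibromo-2-nitrobenzaldehyde | O=Cc1cc(Br)c(Br)cc1[N+](=O)[O-]
F8 | step 2 | (4,5-dibromo-2-nitrophenyl)methanol | OCc1cc(Br)c(Br)cc1[N+](=O)[O-]
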